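The (Z)-C3(O-acyl)–C4(Me)=C5–C6(O-acyl) unit of the ten-membered ring is a 2-ene-1,4-diol diester, and the C12 carboxyl hangs on C7 next to C6. O–C6, O–C3 and the 4Z alkene are therefore cut together, back to the ring diene acid 24 (C3=C4–C5=C6) and isobutyric acid.
Further cuts, in order: C5=C6 (ring-closing metathesis), the C1–C10 epoxide oxygen, the C8 ester, C7–C8 (allylation of aldehyde 8 with bromide 14), and C1–C2 (alkenylalane–allyl coupling).
Forward order: C8–C5 chain, then C7–C8 union, C8 ester, epoxide, ten-membered ring, and the γ-lactone ring last, which gives the target directly.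
Stereochemistry: C2′/C3′ come from Sharpless epoxidation, C7/C8 from a ligand-controlled chromium allylation through a closed transition state, and C1/C10 from the Shi ketone. C6, C3 and the 4Z alkene are relayed from C7 in the key step.

Key step: step 15

Assumption: germacranolide numbering is used throughout (ring C1–C10, C11–C13 acrylate/lactone carbons, C14 on C10, C15 on C4), and the (S,S) ligand of step 10 is taken to give the 8R carbinol; if it favours 8S, its mirror image is used.

Step 1
Reactants: 1 (E)-3-methylpent-2-en-4-yn-1-ol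
Product: 2 (E)-3-methylpenta-2,4-dien-1-ol
Conditions: H2 (1 atm, 1 equiv), Pd/CaCO3–Pb(OAc)2 (Lindlar catalyst), quinoline, Et2O, 0 °C
Reagents that add atoms: none
Why: Lindlar semihydrogenation should stop at the vinyl group of the terminal alkyne and leave the E-trisubstituted alkene untouched.

Step 2
Reactants: 2 (E)-3-methylpenta-2,4-dien-1-ol
Product: 4 (2E)-1-chloro-3-methylpenta-2,4-diene, via dienyl mesylate 3 (not isolated)
Conditions: MsCl, 2,4,6-collidine, LiCl, DMF, 0 °C
Reagents that add atoms: methanesulfonyl chloride CS(=O)(=O)Cl (its atoms stay only in 3); lithium chloride [Li+].[Cl-]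
Why: Mesylation followed by in situ SN2 displacement with chloride under collidine buffering is the standard mild allylic chlorination and keeps the E geometry because no free allyl cation forms.

Step 3
Reactants: 5 but-3-yn-1-ol; 4 (2E)-1-chloro-3-methylpenta-2,4-diene
Product: 7 (3E,6E)-3,7-dimethylnona-3,6,8-trien-1-ol, via alkenylalane 6 (not isolated)
Conditions: Me3Al (3 equiv), Cp2ZrCl2 (25 mol %), CH2Cl2, 0 °C to rt; then 4, Pd(PPh3)4 (5 mol %), THF, rt; aqueous work-up
Reagents that add atoms: trimethylaluminium C[Al](C)C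
Why: Negishi carboalumination adds Me and Al syn with Al on the terminal carbon, which fixes the E C1=C10 alkene, and the Pd-catalysed alkenylalane–allyl chloride coupling then forms C1–C2 with retention; the 3-methylpentadienyl unit is symmetric, so attack at either terminus gives the same skipped triene.

Step 4
Reactants: 7 (3E,6E)-3,7-dimethylnona-3,6,8-trien-1-ol
Product: 8 (3E,6E)-3,7-dimethylnona-3,6,8-trienal
Conditions: Dess–Martin periodinane, NaHCO3, CH2Cl2, 0 °C; used at once
Reagents that add atoms: none
Why: Buffered Dess–Martin oxidation is neutral and fast, so the β,γ-unsaturated aldehyde should form without migration of the C1=C10 alkene into conjugation.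

Step 5
Reactants: 9 acryloyl chloride; 10 2-(trimethylsilyl)ethanol
Product: 11 2-(trimethylsilyl)ethyl acrylate
Conditions: Et3N, CH2Cl2, 0 °C
Reagents that add atoms: none
Why: Simple O-acylation of a primary alcohol; this ester is chosen because fluoride removes it later without touching epoxides or the other esters.

Step 6
Reactants: 11 2-(trimethylsilyl)ethyl acrylate; 12 acrolein
Product: 13 2-(trimethylsilyl)ethyl 3-hydroxy-2-methylidenepent-4-enoate (racemic)
Conditions: DABCO (30 mol %), 1,4-dioxane–H2O, rt
Reagents that add atoms: none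
Why: Morita–Baylis–Hillman reaction, in which the amine–acrylate enolate adds 1,2 to acrolein; the racemic carbinol center is erased in step 7.

Step 7
Reactants: 13 2-(trimethylsilyl)ethyl 3-hydroxy-2-methylidenepent-4-enoate
Product: 14 2-(trimethylsilyl)ethyl (2Z)-2-(bromomethyl)penta-2,4-dienoate
Conditions: PBr3 (0.4 equiv), Et2O, −10 to 0 °C
Reagents that add atoms: phosphorus tribromide BrP(Br)Br
Why: SN2′ bromination of a Baylis–Hillman alcohol gives the conjugated primary allylic bromide with the vinyl group cis to CH2Br; any allylic isomer would give the same pentadienylmetal in step 10.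

Step 8
Reactants: 15 (E)-2-methylbut-2-en-1-ol
Product: 16 [(2S,3S)-2,3-dimethyloxiran-2-yl]methanol
Conditions: Ti(OiPr)4 (10 mol %), L-(+)-diisopropyl tartrate (12 mol %), t-BuOOH, 4 Å molecular sieves, CH2Cl2, −20 °C
Reagents that add atoms: tert-butyl hydroperoxide CC(C)(C)OO
Why: Sharpless asymmetric epoxidation; the L-(+)-tartrate complex delivers oxygen to the face of the E allylic alcohol that gives the (2S,3S) epoxy alcohol, which sets C2′ and C3′.

Step 9
Reactants: 16 [(2S,3S)-2,3-dimethyloxiran-2-yl]methanol
Product: 17 (2R,3S)-2,3-dimethyloxirane-2-carboxylic acid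
Conditions: RuCl3 (2 mol %), NaIO4, CCl4–MeCN–H2O, 0 °C to rt
Reagents that add atoms: sodium periodate [Na+].[O-]I(=O)(=O)=O
Why: RuO4 oxidation takes primary epoxy alcohols to glycidic acids without opening the epoxide, so both centers are kept (the C2′ descriptor changes only through priorities).

Step 10
Reactants: 8 (3E,6E)-3,7-dimethylnona-3,6,8-trienal; 14 2-(trimethylsilyl)ethyl (2Z)-2-(bromomethyl)penta-2,4-dienoate
Product: 19 2-(trimethylsilyl)ethyl (3R,4R,6E,9E)-3-ethenyl-4-hydroxy-6,10-dimethyl-2-methylidenedodeca-6,9,11-trienoate, via trimethylsilyl ether 18 (not isolated)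
Conditions: CrCl2 (10 mol %), (S,S)-1,8-bis(4-isopropyl-4,5-dihydrooxazol-2-yl)-3,6-diphenyl-9H-carbazole (12 mol %), Mn powder, Me3SiCl, iPr2NEt (30 mol %), THF, rt; then 1 M HCl, THF, 0 °C
Reagents that add atoms: chlorotrimethylsilane C[Si](C)(C)Cl (its atoms stay only in 18)
Why: Catalytic asymmetric Nozaki–Hiyama–Kishi allylation, in which the 2-(alkoxycarbonyl)pentadienylchromium reagent reacts at its central carbon C7 through a closed chair transition state to give the 7,8-syn pair, while the tridentate ligand on trivalent chromium selects the aldehyde face (8R, hence 7R).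

Step 11
Reactants: 19 syn alcohol; 17 (2R,3S)-2,3-dimethyloxirane-2-carboxylic acid
Product: 21 2-(trimethylsilyl)ethyl (3R,4R,6E,9E)-4-{[(2R,3S)-2,3-dimethyloxirane-2-carbonyl]oxy}-3-ethenyl-6,10-dimethyl-2-methylidenedodeca-6,9,11-trienoate, via mixed anhydride 20 (not isolated)
Conditions: 2,4,6-trichlorobenzoyl chloride, Et3N, THF, rt; then 19, DMAP, toluene, rt
Reagents that add atoms: 2,4,6-trichlorobenzoyl chloride O=C(Cl)c1c(Cl)cc(Cl)cc1Cl (its atoms stay only in 20)
Why: Yamaguchi esterification acylates the hindered C8 alcohol under non-acidic conditions without touching a stereocenter, blocks closure of an 8,12-lactone, and turns any minor enantiomer of 19 into a separable diastereomer.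

Step 12
Reactants: 21 C8 ester
Product: 22 2-(trimethylsilyl)ethyl (3R,4R,6R,7R,9E)-4-{[(2R,3S)-2,3-dimethyloxirane-2-carbonyl]oxy}-6,7-epoxy-3-ethenyl-6,10-dimethyl-2-methylidenedodeca-9,11-dienoate
Conditions: D-fructose-derived Shi ketone (30 mol %), KHSO5 (as Oxone, 1.3 equiv), K2CO3, Bu4NHSO4 (cat.), MeCN–dimethoxymethane/aq. Na2B4O7–Na2EDTA buffer, 0 °C
Reagents that add atoms: potassium peroxymonosulfate [K+].[O-]S(=O)(=O)OO
Why: Shi asymmetric epoxidation; the chiral dioxirane attacks the isolated electron-rich trisubstituted C1=C10 alkene faster than the conjugated diene, the vinyl group or the acrylate, and its spiro transition state sets (1R,10R) under reagent control.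

Step 13
Reactants: 22 epoxy tetraene
Product: 23 2-(trimethylsilyl)ethyl (1R,3E,5Z,7R,8R,10R)-8-{[(2R,3S)-2,3-dimethyloxirane-2-carbonyl]oxy}-1,10-epoxygermacra-3,5,11(13)-trien-12-oate
Conditions: second-generation Hoveyda–Grubbs catalyst (10 mol %), 1,4-benzoquinone (20 mol %), toluene (0.5 mM), 60 °C
Reagents that add atoms: none
Why: Diene–ene ring-closing metathesis joins the C7 vinyl group to the terminal CH2 of the diene, since the trisubstituted C3=C4 alkene and the acrylate are inert and step 12 has removed the C1=C10 alkene that would otherwise close a cyclopentene; ring strain should allow only the 5Z alkene next to 3E.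

Step 14
Reactants: 23 macrocyclic silylethyl ester
Product: 24 (1R,3E,5Z,7R,8R,10R)-8-{[(2R,3S)-2,3-dimethyloxirane-2-carbonyl]oxy}-1,10-epoxygermacra-3,5,11(13)-trien-12-oic acid
Conditions: Bu4NF (1.5 equiv), THF, 0 °C; aq. NH4Cl
Reagents that add atoms: none
Why: Fluoride attacks silicon and the ester fragments to ethene and Me3SiF (fluoride-induced β-elimination), which at 0 °C should spare both epoxides, the C8 ester and the diene.

Step 15
Reactants: 24 macrocyclic diene acid; 25 isobutyric acid
Product: 27 target CNP0117882.3, via allylpalladium lactone 26 (not isolated)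
Conditions: Pd(OAc)2 (10 mol %), LiCl (20 mol %), iPrCO2Li (2 equiv), p-benzoquinone (1.5 equiv), 25 (10 equiv), acetone, 20 °C
Reagents that add atoms: palladium diacetate CC(=O)[O-].CC(=O)[O-].[Pd+2] and lithium chloride [Li+].[Cl-] (Pd and Cl stand only in 26, not in 27)
Why: Divalent palladium binds the s-cis C3=C4–C5=C6 diene of the ten-membered ring η4 on the face away from the C7 acrylic acid arm, the carboxylate oxygen attacks C6 anti to the metal and closes the γ-lactone (5-exo-trig), and the C3–C5 π-allyl complex 26, whose chloride ligand blocks inner-sphere delivery, is opened at C3 by external isobutyrate, again anti to the metal, after which benzoquinone reoxidizes zerovalent palladium. The closest known reaction type is the palladium-catalysed, ligand-controlled 1,4-acyloxylactonization of cycloalka-2,4-dienylacetic acids with benzoquinone as oxidant. C6 is controlled by C7, because A(1,3) strain across the 5Z alkene keeps H7 in the diene plane, so the arm reaches one face only and the 6,7-trans lactone (6R) results. C3 is controlled by the metal, because both oxygens enter on the same face and C2 sits in the outer (E) position on C3, which translates into 3S. The 4Z alkene follows from the s-cis diene, which places C6 anti on the allyl unit, and the ring should prevent syn–anti exchange. The step needs chemoselectivity for the conjugated diene over the electron-poor acrylate and 1,4- over 1,2-addition, secured by η4 binding and by shielding of C5 by the new lactone, and it needs both epoxides to survive, secured by the lithium isobutyrate buffer.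

Compound list
1 | (E)-3-methylpent-2-en-4-yn-1-ol | OC/C=C(\C)C#C | starting material
2 | (E)-3-methylpenta-2,4-dien-1-ol | OC/C=C(\C)C=C | intermediate
3 | (E)-3-methylpenta-2,4-dienyl methanesulfonate | CS(=O)(=O)OC/C=C(\C)C=C | intermediate
4 | (2E)-1-chloro-3-methylpenta-2,4-diene | ClC/C=C(\C)C=C | intermediate
5 | but-3-yn-1-ol | C#CCCO | starting material
6 | (E)-alkenylalane, Me2Al on C1 and O-AlMe2 on C8 | C[Al](C)/C=C(\C)CCO[Al](C)C | intermediate
7 | (3E,6E)-3,7-dimethylnona-3,6,8-trien-1-ol | OCC/C(C)=C/C/C=C(\C)C=C | intermediate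
8 | (3E,6E)-3,7-dimethylnona-3,6,8-trienal | O=CC/C(C)=C/C/C=C(\C)C=C | intermediate
9 | acryloyl chloride | C=CC(=O)Cl | starting material
10 | 2-(trimethylsilyl)ethanol | C[Si](C)(C)CCO | starting material
11 | 2-(trimethylsilyl)ethyl acrylate | C=CC(=O)OCC[Si](C)(C)C | intermediate
12 | acrolein | C=CC=O | starting material
13 | 2-(trimethylsilyl)ethyl 3-hydroxy-2-methylidenepent-4-enoate (racemic) | C=CC(O)C(=C)C(=O)OCC[Si](C)(C)C | intermediate
14 | 2-(trimethylsilyl)ethyl (2Z)-2-(bromomethyl)penta-2,4-dienoate | BrC/C(C(=O)OCC[Si](C)(C)C)=C\C=C | intermediate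
15 | (E)-2-methylbut-2-en-1-ol | C/C=C(\C)CO | starting material
16 | [(2S,3S)-2,3-dimethyloxiran-2-yl]methanol | OC[C@]1(C)O[C@H]1C | intermediate
17 | (2R,3S)-2,3-dimethyloxirane-2-carboxylic acid | OC(=O)[C@]1(C)O[C@H]1C | intermediate
18 | O-trimethylsilyl ether of 19 | C=C(C(=O)OCC[Si](C)(C)C)[C@@H](C=C)[C@H](O[Si](C)(C)C)C/C(C)=C/C/C=C(\C)C=C | intermediate
19 | 2-(trimethylsilyl)ethyl (3R,4R,6E,9E)-3-ethenyl-4-hydroxy-6,10-dimethyl-2-methylidenedodeca-6,9,11-trienoate (7R,8R, syn) | C=C(C(=O)OCC[Si](C)(C)C)[C@@H](C=C)[C@H](O)C/C(C)=C/C/C=C(\C)C=C | intermediate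
20 | (2R,3S)-2,3-dimethyloxirane-2-carboxylic 2,4,6-trichlorobenzoic anhydride | O=C(OC(=O)c1c(Cl)cc(Cl)cc1Cl)[C@]1(C)O[C@H]1C | intermediate
21 | C8 (2R,3S)-2,3-dimethyloxirane-2-carboxylate of 19 | C=C(C(=O)OCC[Si](C)(C)C)[C@@H](C=C)[C@H](OC(=O)[C@]1(C)O[C@H]1C)C/C(C)=C/C/C=C(\C)C=C | intermediate
22 | (1R,10R)-epoxide of 21 | C=C(C(=O)OCC[Si](C)(C)C)[C@@H](C=C)[C@H](OC(=O)[C@]1(C)O[C@H]1C)C[C@@]2(C)O[C@@H]2C/C=C(\C)C=C | intermediate
23 | macrocyclic (3E,5Z)-diene 2-(trimethylsilyl)ethyl ester | C=C(C(=O)OCC[Si](C)(C)C)[C@H]1/C=C\C(C)=C\C[C@H]2O[C@]2(C)C[C@H]1OC(=O)[C@]1(C)O[C@H]1C | intermediate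
24 | macrocyclic (3E,5Z)-diene acid | C=C(C(=O)O)[C@H]1/C=C\C(C)=C\C[C@H]2O[C@]2(C)C[C@H]1OC(=O)[C@]1(C)O[C@H]1C | intermediate
25 | isobutyric acid | CC(C)C(=O)O | starting material
26 | 6,12-lactone C3–C5 π-allylpalladium chloride, drawn as its C3-bound η1 form with Pd anti to O6 | C=C1C(=O)O[C@@H]2/C=C(/C)[C@H]([Pd]Cl)C[C@H]3O[C@]3(C)C[C@@H](OC(=O)[C@]3(C)O[C@H]3C)[C@@H]12 | intermediate
27 | (1R,3S,4Z,6R,7R,8R,10R)-1,10-epoxy-3-isobutyryloxy-8-[(2R,3S)-2,3-dimethyloxirane-2-carbonyloxy]germacra-4,11(13)-dien-12,6-olide | C=C1C(=O)O[C@@H]2/C=C(/C)[C@@H](OC(=O)C(C)C)C[C@H]3O[C@]3(C)C[C@@H](OC(=O)[C@]3(C)O[C@H]3C)[C@@H]12 | target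

Total step count: 15. Longest linear sequence: 10 (steps 1–4 and 10–15).

Steps most likely to fail

Step 15. The diene may bind s-trans, or the allyl intermediate may undergo syn–anti exchange, with loss of the 4Z geometry. Inner-sphere carboxylate transfer may erode the C3 selectivity. The carboxylic acid medium may open the C1–C10 epoxide. The fallback replaces the oxidative addition by a redox-neutral allylic substitution and sets out from 24. Dimethyldioxirane (1 equiv, acetone, −40 °C) should epoxidize the more substituted C3=C4 alkene of the diene on the face that carries the acid arm, giving the (3S,4S)-vinyl epoxide acid F1. Pd(PPh3)4 in THF then ionizes the allylic C4–O bond with inversion, and the carboxylate attacks C6 with a second inversion (Tsuji–Trost-type 1,4-opening of a vinyl epoxide). The C3 alkoxide holds the metal in a six-membered chelate that favours the 4Z alkene, and the product is the 3-hydroxy lactone F2. Acylation with isobutyric anhydride and DMAP comes back to the route at 27.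

Step 13. Ring closure may lose to oligomerization because of ring strain, and heating may start a 1,5-hydrogen shift from C7 across the Z-diene. The fallback uses a temporary ring as a conformational lock and sets out from 19.
- Catalytic camphorsulfonic acid closes the cis-8,12-lactone F3, which holds the C7 vinyl group and the C9 chain on the same side.
- Shi epoxidation as in step 12 gives the epoxy lactone F4.
- Metathesis gives the bicyclic macrocyclic 8,12-olide F5.
- LiOH in THF–H2O opens the lactone to the lithium hydroxy carboxylate F6, which is alkylated in the same flask with allyl bromide in DMF to the hydroxy allyl ester F7.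
- Yamaguchi acylation with 17 gives the allyl ester F8.
- Pd(PPh3)4 with morpholine removes the allyl group and comes back to the route at 24.

Step 10. Face selection on an unbranched, enolizable β,γ-unsaturated aldehyde may be poor, and the aldehyde may isomerize during a slow catalytic reaction. The fallback gives up catalyst control for a resolution that costs no extra step and sets out from 8 and 14. An indium-mediated Barbier reaction (In powder, THF–H2O, rt) should give the syn adduct as a racemate, that is 19 together with its enantiomer F9. Esterification with enantiopure 17 as in step 11 gives 21 and the (7S,8S) diastereomeric ester F10. These are separated by chromatography, and the route is rejoined at 21.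

Further compounds
F1 | step 15 | (3S,4S)-3,4-epoxide of acid 24 (vinyl epoxide acid, oxygen on the face of the C11 arm) | C=C(C(=O)O)[C@H]1/C=C\[C@]2(C)O[C@H]2C[C@H]3O[C@]3(C)C[C@H]1OC(=O)[C@]1(C)O[C@H]1C
F2 | step 15 | 3-O-deacyl target, (3S)-3-hydroxy-6,12-olide | C=C1C(=O)O[C@@H]2/C=C(/C)[C@@H](O)C[C@H]3O[C@]3(C)C[C@@H](OC(=O)[C@]3(C)O[C@H]3C)[C@@H]12
F3 | step 13 | cis-8,12-lactone of 19 (α-methylene-γ-butyrolactone with C7 vinyl and C8 trienyl chain cis) | C=C1C(=O)O[C@H](C/C(C)=C/C/C=C(\C)C=C)[C@@H]1C=C
F4 | step 13 | (1R,10R)-epoxide of F3 | C=C1C(=O)O[C@H](C[C@@]2(C)O[C@@H]2C/C=C(\C)C=C)[C@@H]1C=C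
F5 | step 13 | (3E,5Z)-1,10-epoxygermacra-3,5,11(13)-trien-12,8-olide | C=C1C(=O)O[C@@H]2C[C@@]3(C)O[C@@H]3C/C=C(C)/C=C\[C@H]12
F6 | step 13 | lithium 8-hydroxy-1,10-epoxygermacra-3,5,11(13)-trien-12-oate | [Li+].C=C(C(=O)[O-])[C@H]1/C=C\C(C)=C\C[C@H]2O[C@]2(C)C[C@H]1O
F7 | step 13 | allyl 8-hydroxy-1,10-epoxygermacra-3,5,11(13)-trien-12-oate | C=C(C(=O)OCC=C)[C@H]1/C=C\C(C)=C\C[C@H]2O[C@]2(C)C[C@H]1O
F8 | step 13 | allyl ester analogue of 23 | C=C(C(=O)OCC=C)[C@H]1/C=C\C(C)=C\C[C@H]2O[C@]2(C)C[C@H]1OC(=O)[C@]1(C)O[C@H]1C
F9 | step 10 | enantiomer of 19 (7S,8S) | C=C(C(=O)OCC[Si](C)(C)C)[C@H](C=C)[C@@H](O)C/C(C)=C/C/C=C(\C)C=C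
F10 | step 10 | (7S,8S) diastereomer of 21 | C=C(C(=O)OCC[Si](C)(C)C)[C@H](C=C)[C@@H](OC(=O)[C@]1(C)O[C@H]1C)C/C(C)=C/C/C=C(\C)C=C
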